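The theta run lost substrate over 48.0 h at 1.6 M of reagent. The delta flask has the same charge with 2.40 M of reagent, and it is asked about at 50 h.

| setting | delta | theta | flask |
|---|---|---|---|
| left-handed substrate | 0.80 M | 0.80 M | 0.80 M |
| right-handed substrate | 0.80 M | 0.80 M | 0.80 M |
| reagent | 2.4 M | 1.6 M | 2.40 M |
| free catalyst | 1.3 mM | 1.3 mM | 1.3 mM |
| impurity | 0.27 mM | 0.27 mM | 0.27 mM |
| remark | the very flask that is asked about, followed so far | run made earlier |  |
| time |  |  | 50 h |

| run | time / h | left-handed substrate / % | right-handed substrate / % | left-handed product / % |
|---|---|---|---|---|
| delta | 1.33 | 52 | 50 | 0 |
| delta | 2.50 | 46 | 50 | 1 |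
| delta | 4.00 | 47 | 48 | 3 |
| delta | 5.00 | 48 | 47 | 3 |
| delta | 6.00 | 45 | 49 | 3 |
| theta | 4.00 | 48 | 46 | 1 |
| theta | 12.0 | 46 | 48 | 5 |
| theta | 25.0 | 41 | 43 | 8 |
| theta | 40.0 | 41 | 43 | 11 |
| theta | 48.0 | 39 | 41 | 14 |

(readings scatter by 1.5 percentage points)

- part of the left-handed substrate and right-handed substrate charged together that has reacted at 50 h
- excess of left-handed product over right-handed product in the product at 50 h
- excess of right-handed substrate over left-handed substrate among what is left of the two at 50 h

- free catalyst is single-handed; left-handed substrate and right-handed substrate are mirror images of each other, charged as a racemate, each of them at the stated concentration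
- candidate steps: free catalyst + left-handed substrate <-> catalyst intermediate A; free catalyst + right-handed substrate <-> catalyst intermediate B; reagent + catalyst intermediate A -> free catalyst + left-handed product; reagent + catalyst intermediate B -> free catalyst + right-handed product; left-handed product <-> right-handed product; reagent -> decomposition product; free catalyst + impurity -> spent catalyst
- an excess is the difference of the two amounts in percent of their sum
- an excess is below zero if the other one leads

The reckoning made here, separate from the forecast, counts turnovers. One impurity takes out one free catalyst, and each remaining catalyst carries substrate to product at a pace taken in proportion to reagent: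

reacted part = turnover frequency × (reagent ÷ theta reagent) × time × (free catalyst − impurity) ÷ substrate charged

One percent of error in the free catalyst charge moves the reacted part by 1.26 percent. The same error in the impurity charge moves it by 0.262 percent, and in the reagent by one percent. The frequency also counts one for one, and it is the weak term. It rests on a reacted part of 20.0%, taken from two readings, each with a scatter of 1.5 percentage points.

Theta holds 1.03 mM of working catalyst.

turnover frequency = 6.47 h⁻¹

This is the substrate converted per hour by each working catalyst in theta, on average over that run.

turnovers in delta = 485

reacted part in delta = 31.2%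

This stands below the forecast's 36%. The forecast puts the reacted part between 26% and 48%, the product excess at 20% and the substrate excess at 10%, and adds: “Slow product racemisation cannot be excluded”.

The delta flask gives a reacted part of 36.3%, a product excess of 0.237% and a substrate excess of 4.25%.

    free catalyst + left-handed substrate ⇌ catalyst intermediate A (K = 0.400 M⁻¹, k = 15000 M⁻¹ h⁻¹)
    free catalyst + right-handed substrate ⇌ catalyst intermediate B (K = 1.00 M⁻¹, k = 3700 M⁻¹ h⁻¹)
    reagent + catalyst intermediate A → free catalyst + left-handed product (k = 22.0 M⁻¹ h⁻¹)
    reagent + catalyst intermediate B → free catalyst + right-handed product (k = 7.30 M⁻¹ h⁻¹)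
    left-handed product ⇌ right-handed product (k = 0.180 h⁻¹)
    reagent → decomposition product (k = 8.90 × 10⁻⁵ h⁻¹)
    free catalyst + impurity → spent catalyst (k = 1.60 × 10⁵ M⁻¹ h⁻¹)

The delta flask's reacted part amounts to 563 turnovers, against 485 counted from theta. Forecast and flask part on the product excess; in the delta flask the two product forms relax into each other with a half-life of 1.93 h, short against 50 h. The delta flask's reacted part stands where it does in part because of the way back from catalyst intermediate A, together with the time given: with that way back struck out the run gives 59.7%, and ten times the time gives 97.2%. In the neighbour with 0.0022 M of free catalyst, 1.93 mM works, and 485 turnovers give 58.6%. The computed result is 55.9%.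

Readings and results are calculated on assumed constants, and the scatter is random.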